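Ring C is cut at O1–C8a and C4–C4a, which leads back to a C4a–C8a aryne of ring A and the potassium alkoxide of an (S)-3-aryl-3-hydroxy Weinreb amide; the five benzyl-type groups come off last.
What makes this possible: O1 (on C8a) and the C4 carbonyl carbon (on C4a) are neighbours on ring A, and the C5 oxygen next to C4a polarises the aryne so that oxygen enters at C8a and carbon is acylated at C4a.
Ring A is built from 3,5-bis(benzyloxy)phenol by para-formylation, C3 chain extension, MeMgBr addition, ortho-bromination, retro-Brook silylation, triflation and benzyloxymethyl protection.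
Ring B with C2–C4 comes from 3,4-bis(benzyloxy)benzoic acid; ring C closes in the aryne annulation, and one hydrogenolysis then frees the four phenols and the tertiary alcohol.
C2 is set by asymmetric hydrogenation of the beta-keto ester with [RuCl(p-cymene)((R)-BINAP)]Cl and is carried through because the C2–O bond is never broken and the C4 ketone stays masked until quench.

Key step: step 11

Remark: flavanone locants (O1, C2–C4, C4a, C5–C8, C8a) are used for the corresponding atoms of every intermediate, and 3,5-bis(benzyloxy)phenol is assumed to be a catalogue compound.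

Step 1
Reactants: 1 3,5-bis(benzyloxy)phenol
Product: 3 2,6-bis(benzyloxy)-4-hydroxybenzaldehyde, via iminium chloride 2 (not isolated)
Conditions: POCl3, DMF, 0 °C → rt; then ice–water
Reagents that add atoms: N,N-dimethylformamide CN(C)C=O; water O
Why: Vilsmeier–Haack formylation, in which the bulky chloroiminium electrophile should enter para to the free hydroxyl (between the two benzyloxy groups), as is usual for 3,5-dialkoxyphenols, the minor ortho-hydroxy isomer being removed by chromatography.

Step 2
Reactants: 3 2,6-bis(benzyloxy)-4-hydroxybenzaldehyde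
Product: 4 methyl (E)-3-[2,6-bis(benzyloxy)-4-hydroxyphenyl]prop-2-enoate
Conditions: Ph3P=CHCO2Me, PhMe, 110 °C
Reagents that add atoms: methyl (triphenylphosphoranylidene)acetate COC(=O)C=P(c1ccccc1)(c1ccccc1)c1ccccc1
Why: Wittig olefination with a stabilised ylide, which tolerates the free phenol and should give the E-enoate, whose geometry is erased in the next step.

Step 3
Reactants: 4 methyl (E)-3-[2,6-bis(benzyloxy)-4-hydroxyphenyl]prop-2-enoate
Product: 5 methyl 3-[2,6-bis(benzyloxy)-4-hydroxyphenyl]propanoate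
Conditions: NaBH4, NiCl2·6H2O (cat.), MeOH–THF, 0 °C
Reagents that add atoms: none
Why: Conjugate reduction of the cinnamate double bond by Ni2B formed in situ from NiCl2·6H2O and NaBH4, which should leave the aryl benzyl ethers and the ester untouched where hydrogenation over palladium would not.

Step 4
Reactants: 5 methyl 3-[2,6-bis(benzyloxy)-4-hydroxyphenyl]propanoate
Product: 6 3,5-bis(benzyloxy)-4-(3-hydroxy-3-methylbutyl)phenol
Conditions: MeMgBr (5 equiv), THF, 0 °C → rt; aq. NH4Cl
Reagents that add atoms: methylmagnesium bromide C[Mg]Br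
Why: Double Grignard addition to the ester should give the tertiary alcohol, the first equivalent being consumed by the phenol, whose bromomagnesium phenoxide is inert.

Step 5
Reactants: 6 3,5-bis(benzyloxy)-4-(3-hydroxy-3-methylbutyl)phenol
Product: 7 2-bromo-3,5-bis(benzyloxy)-4-(3-hydroxy-3-methylbutyl)phenol
Conditions: NBS (1.0 equiv), CH2Cl2, −78 °C
Reagents that add atoms: N-bromosuccinimide O=C1CCC(=O)N1Br
Why: Electrophilic aromatic bromination ortho to the hydroxyl of a symmetric ring whose two open positions (C4a and C8) are equivalent, so one equivalent of NBS at low temperature should give a single monobromide.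

Step 6
Reactants: 7 2-bromo-3,5-bis(benzyloxy)-4-(3-hydroxy-3-methylbutyl)phenol
Product: 11 3,5-bis(benzyloxy)-4-(3-hydroxy-3-methylbutyl)-2-(trimethylsilyl)phenyl trifluoromethanesulfonate, via bis(trimethylsilyl) ether 8 (not isolated), via lithium phenoxide 9 (not isolated), via silyl ether triflate 10 (not isolated)
Conditions: HMDS, TMSOTf (cat.), CH2Cl2, rt, evaporation; n-BuLi, THF, −78 °C; PhNTf2, −78 °C → rt; then 1 M aq. HCl, THF, 0 °C
Reagents that add atoms: hexamethyldisilazane C[Si](C)(C)N[Si](C)(C)C; N-phenylbis(trifluoromethanesulfonimide) O=S(=O)(N(c1ccccc1)S(=O)(=O)C(F)(F)F)C(F)(F)F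
Why: Bromine–lithium exchange on the bis-silyl ether triggers the retro-Brook 1,3-shift of silicon from oxygen to C4a, the lithium phenoxide is then triflated by PhNTf2 (which spares the tertiary silyl ether), and brief dilute acid should remove only the labile tertiary O–SiMe3 group.

Step 7
Reactants: 11 3,5-bis(benzyloxy)-4-(3-hydroxy-3-methylbutyl)-2-(trimethylsilyl)phenyl trifluoromethanesulfonate
Product: 12 3,5-bis(benzyloxy)-4-[3-(benzyloxymethoxy)-3-methylbutyl]-2-(trimethylsilyl)phenyl trifluoromethanesulfonate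
Conditions: BOMCl, i-Pr2NEt, n-Bu4NI (cat.), ClCH2CH2Cl, 50 °C
Reagents that add atoms: benzyl chloromethyl ether ClCOCc1ccccc1
Why: O-alkylation of the hindered tertiary alcohol by the iodide-activated chloromethyl ether under amine base (acetal-type etherification) is fluoride-free, so the silyl triflate should survive, and it installs a group that hydrogenolysis removes.

Step 8
Reactants: 13 3,4-bis(benzyloxy)benzoic acid
Product: 16 methyl 3-[3,4-bis(benzyloxy)phenyl]-3-oxopropanoate, via acyl imidazolide 14 (not isolated), via acylmalonate 15 (not isolated)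
Conditions: 1,1'-carbonyldiimidazole, THF, rt; then KO2CCH2CO2Me, MgCl2, Et3N, MeCN, rt → 50 °C; aq. HCl
Reagents that add atoms: potassium methyl malonate COC(=O)CC(=O)[O-].[K+]
Why: The acyl imidazolide C-acylates the magnesium enolate of the malonate half ester (decarboxylative Claisen condensation), and loss of carbon dioxide on acidification should give the beta-keto ester without self-condensation.

Step 9
Reactants: 16 methyl 3-[3,4-bis(benzyloxy)phenyl]-3-oxopropanoate
Product: 17 methyl (S)-3-[3,4-bis(benzyloxy)phenyl]-3-hydroxypropanoate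
Conditions: H2 (50 atm), [RuCl(p-cymene)((R)-BINAP)]Cl (1 mol%), MeOH, 50 °C
Reagents that add atoms: none
Why: Noyori asymmetric hydrogenation of a beta-keto ester, in which chelation of the ester to the (R)-BINAP ruthenium hydride directs hydrogen to the ketone face that gives the (S)-carbinol (the sense established for aroylacetates), while benzyl ethers are inert to this catalyst.

Step 10
Reactants: 17 methyl (S)-3-[3,4-bis(benzyloxy)phenyl]-3-hydroxypropanoate
Product: 18 (S)-3-[3,4-bis(benzyloxy)phenyl]-3-hydroxy-N-methoxy-N-methylpropanamide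
Conditions: MeNH(OMe)·HCl, i-PrMgCl, THF, −20 → 0 °C; aq. NH4Cl
Reagents that add atoms: N,O-dimethylhydroxylamine hydrochloride CNOC.Cl
Why: Aminolysis of the ester by the chloromagnesium amide of N,O-dimethylhydroxylamine (Weinreb amide formation) should proceed on the magnesium alkoxide of the free carbinol at low temperature without retro-aldol cleavage, so the configuration is kept.

Step 11
Reactants: 12 3,5-bis(benzyloxy)-4-[3-(benzyloxymethoxy)-3-methylbutyl]-2-(trimethylsilyl)phenyl trifluoromethanesulfonate; 18 (S)-3-[3,4-bis(benzyloxy)phenyl]-3-hydroxy-N-methoxy-N-methylpropanamide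
Product: 23 (2S)-5,7-bis(benzyloxy)-2-[3,4-bis(benzyloxy)phenyl]-6-[3-(benzyloxymethoxy)-3-methylbutyl]chroman-4-one, via potassium alkoxide 19 (not isolated), via aryne 20 (not isolated), via aryl anion 21 (not isolated), via tetrahedral adduct 22 (not isolated)
Conditions: 18, KH (1 equiv per 18), THF, 0 °C; then 12, KF, 18-crown-6, THF, 0 °C → rt; aq. NH4Cl, 0 °C
Reagents that add atoms: none
Why: Proposed new method: fluoride attacks silicon in 12 and triflate leaves to give aryne 20, the preformed alkoxide 19 adds at C8a, and the C4a carbanion 21 attacks the amide carbonyl to give the stable tetrahedral adduct 22, which releases the C4 ketone only on quench. The closest known reaction type is the fluoride-triggered annulation of arynes with salicylate esters to xanthones (heteroatom addition followed by intramolecular acyl capture), extended here to an aliphatic alkoxide and to a ring carrying an enolisable position. Ring C closes by a 6-exo-trig addition of C4a to C4 after the intermolecular O1–C8a bond formation. No stereocentre is created: C2 comes from 18 with its C–O bond untouched, and because the ketone stays masked in 22 until the mildly acidic quench, no base meets an enolisable flavanone that could open to the chalcone. The step needs regioselective addition to the aryne, which the C5 benzyloxy group should secure by inductively distorting the C4a–C8a triple bond so that the nucleophile enters at the distal, unhindered C8a and the charge settles on C4a next to oxygen. Proton quench of 21 is limited by KH (dihydrogen as the only by-product), by THF in place of acetonitrile and by an amide whose alpha hydrogens are far less acidic than those of an ester.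

Step 12
Reactants: 23 (2S)-5,7-bis(benzyloxy)-2-[3,4-bis(benzyloxy)phenyl]-6-[3-(benzyloxymethoxy)-3-methylbutyl]chroman-4-one
Product: 24 (2S)-2-(3,4-dihydroxyphenyl)-5,7-dihydroxy-6-(3-hydroxy-3-methylbutyl)chroman-4-one
Conditions: H2 (1 atm), 10% Pd/C, EtOAc–MeOH, rt
Reagents that add atoms: none
Why: Catalytic hydrogenolysis should cleave the four aryl benzyl ethers and the benzyloxymethyl acetal (whose hemiacetal then loses formaldehyde) under neutral conditions that neither epimerise C2 nor cyclise the tertiary alcohol onto a neighbouring phenol.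

Compound list
1 | 3,5-bis(benzyloxy)phenol | Oc1cc(OCc2ccccc2)cc(OCc2ccccc2)c1 | starting material
2 | N-[2,6-bis(benzyloxy)-4-hydroxybenzylidene]-N-methylmethanaminium chloride | C[N+](C)=Cc1c(OCc2ccccc2)cc(O)cc1OCc1ccccc1.[Cl-] | intermediate
3 | 2,6-bis(benzyloxy)-4-hydroxybenzaldehyde | O=Cc1c(OCc2ccccc2)cc(O)cc1OCc1ccccc1 | intermediate
4 | methyl (E)-3-[2,6-bis(benzyloxy)-4-hydroxyphenyl]prop-2-enoate | COC(=O)/C=C/c1c(OCc2ccccc2)cc(O)cc1OCc1ccccc1 | intermediate
5 | methyl 3-[2,6-bis(benzyloxy)-4-hydroxyphenyl]propanoate | COC(=O)CCc1c(OCc2ccccc2)cc(O)cc1OCc1ccccc1 | intermediate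
6 | 3,5-bis(benzyloxy)-4-(3-hydroxy-3-methylbutyl)phenol | CC(C)(O)CCc1c(OCc2ccccc2)cc(O)cc1OCc1ccccc1 | intermediate
7 | 2-bromo-3,5-bis(benzyloxy)-4-(3-hydroxy-3-methylbutyl)phenol | CC(C)(O)CCc1c(OCc2ccccc2)cc(O)c(Br)c1OCc1ccccc1 | intermediate
8 | {2-bromo-3,5-bis(benzyloxy)-4-[3-methyl-3-(trimethylsilyloxy)butyl]phenoxy}trimethylsilane | CC(C)(O[Si](C)(C)C)CCc1c(OCc2ccccc2)cc(O[Si](C)(C)C)c(Br)c1OCc1ccccc1 | intermediate
9 | lithium 3,5-bis(benzyloxy)-4-[3-methyl-3-(trimethylsilyloxy)butyl]-2-(trimethylsilyl)phenoxide | CC(C)(O[Si](C)(C)C)CCc1c(OCc2ccccc2)cc([O-])c([Si](C)(C)C)c1OCc1ccccc1.[Li+] | intermediate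
10 | 3,5-bis(benzyloxy)-4-[3-methyl-3-(trimethylsilyloxy)butyl]-2-(trimethylsilyl)phenyl trifluoromethanesulfonate | CC(C)(O[Si](C)(C)C)CCc1c(OCc2ccccc2)cc(OS(=O)(=O)C(F)(F)F)c([Si](C)(C)C)c1OCc1ccccc1 | intermediate
11 | 3,5-bis(benzyloxy)-4-(3-hydroxy-3-methylbutyl)-2-(trimethylsilyl)phenyl trifluoromethanesulfonate | CC(C)(O)CCc1c(OCc2ccccc2)cc(OS(=O)(=O)C(F)(F)F)c([Si](C)(C)C)c1OCc1ccccc1 | intermediate
12 | 3,5-bis(benzyloxy)-4-[3-(benzyloxymethoxy)-3-methylbutyl]-2-(trimethylsilyl)phenyl trifluoromethanesulfonate | CC(C)(OCOCc1ccccc1)CCc1c(OCc2ccccc2)cc(OS(=O)(=O)C(F)(F)F)c([Si](C)(C)C)c1OCc1ccccc1 | intermediate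
13 | 3,4-bis(benzyloxy)benzoic acid | O=C(O)c1ccc(OCc2ccccc2)c(OCc2ccccc2)c1 | starting material
14 | [3,4-bis(benzyloxy)phenyl](1H-imidazol-1-yl)methanone | O=C(c1ccc(OCc2ccccc2)c(OCc2ccccc2)c1)n1ccnc1 | intermediate
15 | 2-[3,4-bis(benzyloxy)benzoyl]-3-methoxy-3-oxopropanoic acid (present as its magnesium chelate) | COC(=O)C(C(=O)O)C(=O)c1ccc(OCc2ccccc2)c(OCc2ccccc2)c1 | intermediate
16 | methyl 3-[3,4-bis(benzyloxy)phenyl]-3-oxopropanoate | COC(=O)CC(=O)c1ccc(OCc2ccccc2)c(OCc2ccccc2)c1 | intermediate
17 | methyl (S)-3-[3,4-bis(benzyloxy)phenyl]-3-hydroxypropanoate | COC(=O)C[C@@H](c1ccc(OCc2ccccc2)c(OCc2ccccc2)c1)O | intermediate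
18 | (S)-3-[3,4-bis(benzyloxy)phenyl]-3-hydroxy-N-methoxy-N-methylpropanamide | CON(C)C(=O)C[C@@H](c1ccc(OCc2ccccc2)c(OCc2ccccc2)c1)O | intermediate
19 | potassium (S)-1-[3,4-bis(benzyloxy)phenyl]-3-[methoxy(methyl)amino]-3-oxopropan-1-olate | CON(C)C(=O)C[C@@H](c1ccc(OCc2ccccc2)c(OCc2ccccc2)c1)[O-].[K+] | intermediate
20 | 3,5-bis(benzyloxy)-4-[3-(benzyloxymethoxy)-3-methylbutyl]-1,2-didehydrobenzene | CC(C)(OCOCc1ccccc1)CCC1=C(OCc2ccccc2)C#CC=C1OCc1ccccc1 | intermediate
21 | potassium aryl anion: (S)-3-[3,4-bis(benzyloxy)phenyl]-3-{3,5-bis(benzyloxy)-4-[3-(benzyloxymethoxy)-3-methylbutyl]-2-potassiophenoxy}-N-methoxy-N-methylpropanamide | CON(C)C(=O)C[C@@H](c1ccc(OCc2ccccc2)c(OCc2ccccc2)c1)Oc1cc(OCc2ccccc2)c(CCC(C)(C)OCOCc2ccccc2)c(OCc2ccccc2)c1[K] | intermediate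
22 | potassium (2S)-5,7-bis(benzyloxy)-2-[3,4-bis(benzyloxy)phenyl]-6-[3-(benzyloxymethoxy)-3-methylbutyl]-4-[methoxy(methyl)amino]chroman-4-olate | CC(C)(OCOCc1ccccc1)CCc1c(OCc2ccccc2)cc2c(c1OCc1ccccc1)C([O-])(N(C)OC)C[C@@H](c1ccc(OCc3ccccc3)c(OCc3ccccc3)c1)O2.[K+] | intermediate
23 | (2S)-5,7-bis(benzyloxy)-2-[3,4-bis(benzyloxy)phenyl]-6-[3-(benzyloxymethoxy)-3-methylbutyl]chroman-4-one | CC(C)(OCOCc1ccccc1)CCc1c(OCc2ccccc2)cc2c(c1OCc1ccccc1)C(=O)C[C@@H](c1ccc(OCc3ccccc3)c(OCc3ccccc3)c1)O2 | intermediate
24 | (2S)-2-(3,4-dihydroxyphenyl)-5,7-dihydroxy-6-(3-hydroxy-3-methylbutyl)chroman-4-one | CC(C)(O)CCc1c(O)cc2c(c1O)C(=O)C[C@@H](c1ccc(O)c(O)c1)O2 | target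

Total step count: 12 (steps 1–7 for the ring A fragment, steps 8–10 for the amide fragment, step 11 annulation, step 12 deprotection).
Longest linear sequence: 9 steps (steps 1–7, 11 and 12) from 3,5-bis(benzyloxy)phenol.

Steps most likely to fail

Step 11. The C4a carbanion may be protonated before it reaches the amide carbonyl. The potassium alkoxide may also dehydrate by base-induced elimination, fragment by retro-aldol cleavage, or attack sulfur of the triflate instead of waiting for the aryne. The fallback uses only known reactions, sets out from 7 and 16 and comes back to the route at 24. Keto ester 16 would be hydrogenated with the enantiomeric complex [RuCl(p-cymene)((S)-BINAP)]Cl to methyl (R)-3-[3,4-bis(benzyloxy)phenyl]-3-hydroxypropanoate F1 and converted under the conditions of step 10 into (R)-3-[3,4-bis(benzyloxy)phenyl]-3-hydroxy-N-methoxy-N-methylpropanamide F2. Mitsunobu etherification of bromophenol 7 with F2 (PPh3, DIAD, THF, 0 °C) would form the O1–C2 bond with inversion and give (S)-3-[3,4-bis(benzyloxy)phenyl]-3-[2-bromo-3,5-bis(benzyloxy)-4-(3-hydroxy-3-methylbutyl)phenoxy]-N-methoxy-N-methylpropanamide F3. Deprotonation of the tertiary alcohol with MeLi, bromine–lithium exchange with t-BuLi at −78 °C and Parham cyclisation onto the Weinreb amide would form C4–C4a and give (2S)-5,7-bis(benzyloxy)-2-[3,4-bis(benzyloxy)phenyl]-6-(3-hydroxy-3-methylbutyl)chroman-4-one F4. Hydrogenolysis of F4 under the conditions of step 12 would give 24.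

Step 6. The aryllithium may be protonated or alkylated before silicon migrates, triflation of the hindered phenoxide may be incomplete, or the acid wash may cleave the electron-rich aryl–silicon bond along with the tertiary silyl ether. The fallback replaces halogen–metal exchange by carbamate-directed ortho-metalation, sets out from 6 and comes back at 11. Phenol 6 would be treated with isopropyl isocyanate and catalytic Et3N in CH2Cl2 to give 3,5-bis(benzyloxy)-4-(3-hydroxy-3-methylbutyl)phenyl N-isopropylcarbamate F5. Silylation in situ (TMSOTf, TMEDA), ortho-lithiation with n-BuLi/TMEDA at −78 °C, quench with TMSCl and acidic work-up would give 3,5-bis(benzyloxy)-4-(3-hydroxy-3-methylbutyl)-2-(trimethylsilyl)phenyl N-isopropylcarbamate F6. DBU and Et2NH in MeCN at 40 °C would unmask the phenol, which PhNTf2 triflates in the same flask, selectively over the tertiary alcohol, to give 11.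

Step 1. Formylation ortho to the hydroxyl may compete with the desired para attack, so regioselectivity may be poor. The fallback replaces electrophilic substitution by directed ortho-metalation, sets out from 1 and comes back at 3. Phenol 1 would be silylated (TIPSCl, imidazole, DMF) to [3,5-bis(benzyloxy)phenoxy]triisopropylsilane F7. Lithiation between the two benzyloxy groups (n-BuLi, TMEDA, THF, −20 °C), away from the bulky and poorly coordinating silyloxy group, and quench with DMF would give 2,6-bis(benzyloxy)-4-(triisopropylsilyloxy)benzaldehyde F8. Tetrabutylammonium fluoride in THF at 0 °C would then return 3.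

Further compounds
F1 | step 11 | methyl (R)-3-[3,4-bis(benzyloxy)phenyl]-3-hydroxypropanoate | COC(=O)C[C@H](c1ccc(OCc2ccccc2)c(OCc2ccccc2)c1)O
F2 | step 11 | (R)-3-[3,4-bis(benzyloxy)phenyl]-3-hydroxy-N-methoxy-N-methylpropanamide | CON(C)C(=O)C[C@H](c1ccc(OCc2ccccc2)c(OCc2ccccc2)c1)O
F3 | step 11 | (S)-3-[3,4-bis(benzyloxy)phenyl]-3-[2-bromo-3,5-bis(benzyloxy)-4-(3-hydroxy-3-methylbutyl)phenoxy]-N-methoxy-N-methylpropanamide | CON(C)C(=O)C[C@@H](c1ccc(OCc2ccccc2)c(OCc2ccccc2)c1)Oc1cc(OCc2ccccc2)c(CCC(C)(C)O)c(OCc2ccccc2)c1Br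
F4 | step 11 | (2S)-5,7-bis(benzyloxy)-2-[3,4-bis(benzyloxy)phenyl]-6-(3-hydroxy-3-methylbutyl)chroman-4-one | CC(C)(O)CCc1c(OCc2ccccc2)cc2c(c1OCc1ccccc1)C(=O)C[C@@H](c1ccc(OCc3ccccc3)c(OCc3ccccc3)c1)O2
F5 | step 6 | 3,5-bis(benzyloxy)-4-(3-hydroxy-3-methylbutyl)phenyl N-isopropylcarbamate | CC(C)NC(=O)Oc1cc(OCc2ccccc2)c(CCC(C)(C)O)c(OCc2ccccc2)c1
F6 | step 6 | 3,5-bis(benzyloxy)-4-(3-hydroxy-3-methylbutyl)-2-(trimethylsilyl)phenyl N-isopropylcarbamate | CC(C)NC(=O)Oc1cc(OCc2ccccc2)c(CCC(C)(C)O)c(OCc2ccccc2)c1[Si](C)(C)C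
F7 | step 1 | [3,5-bis(benzyloxy)phenoxy]triisopropylsilane | CC(C)[Si](Oc1cc(OCc2ccccc2)cc(OCc2ccccc2)c1)(C(C)C)C(C)C
F8 | step 1 | 2,6-bis(benzyloxy)-4-(triisopropylsilyloxy)benzaldehyde | CC(C)[Si](Oc1cc(OCc2ccccc2)c(C=O)c(OCc2ccccc2)c1)(C(C)C)C(C)C
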